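A single target reading is a poor thing to feed a model: Thursday's last one is 0.3 %, with a scatter of 0.3 percentage points on it. You have starting material and first nucleophile under a held gas, and you want to know how other capture product stands against target, early and late.

| setting | Friday's | Saturday's | Thursday's | flask |
|---|---|---|---|---|
| starting material | 0.40 M | 0.40 M | 0.20 M | 0.40 M |
| first nucleophile | 0.28 M | 0.63 M | 0.42 M | 0.420 M |
| gas | 61 mM (held) | 61 mM (held) | 61 mM (held) | 61 mM (held) |
| remark | run made earlier | run made earlier | run made earlier |  |
| time |  |  |  | 30 h |

| run | time / h | other capture product / % | target / % |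
|---|---|---|---|
| Friday's | 5.00 | 25.0 | 0.7 |
| Friday's | 12.0 | 50.8 | 0.6 |
| Friday's | 25.0 | 76.9 | 0.3 |
| Friday's | 40.0 | 89.6 | 0 |
| Saturday's | 5.00 | 24.5 | 2.0 |
| Saturday's | 12.0 | 49.0 | 1.0 |
| Saturday's | 25.0 | 75.6 | 0 |
| Saturday's | 40.0 | 89.0 | 0.3 |
| Thursday's | 3.00 | 15.2 | 1.5 |
| Thursday's | 6.00 | 28.6 | 1.1 |
| Thursday's | 15.0 | 58.4 | 0.4 |
| Thursday's | 40.0 | 89.7 | 0.3 |

(each reading ± 0.3 percentage points)

1. ratio of other capture product to target at 25 min
2. ratio of other capture product to target at 30 h
3. which of other capture product and target there is more of at 30 h

- what was read earlier has a scatter of 0.3 percentage points, one standard deviation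
- at the start none of the gas is in solution

One thing looks contradictory. After 5.00 h, Saturday's run, with first nucleophile at 0.63 M against Friday's 0.28 M, shows target at 2.0 % against 0.7 %, yet other capture product reads 24.5 % against 25.0 %. It clears once you replace each wandering target curve by its mean. Thursday's run, which has the flask's first nucleophile, gives 1.61 % as its hold share, the summed target readings over the summed fractions of the charge not yet read as either product. Friday's hold share is 1.02 % and Saturday's 2.08 %, so these two runs, which differ in first nucleophile, read target as a small side pool whose share is larger with more first nucleophile, while the remainder after 40.0 h reads 10.4 %, 10.7 % and 10.0 % in Friday's, Saturday's and Thursday's runs, as behind a rate-limiting step.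

My reckoning for the flask takes Thursday's remainder at 40.0 h back along an exponential to 17.8 % at 30 h, which gives target 0.287 %, other capture product 81.9 % and a ratio of 286. It says nothing firm for 25 min, since that is earlier than the first reading, at 3.00 h.

The forecast gives 1 early (“Ratio about 1, very uncertain”), 290 late, and other capture product ahead.

The flask gives 3.61 early and 344 late, with other capture product ahead, 82.1 % against 0.239 %.

    starting material → intermediate (k = 0.00100 /min)
    first nucleophile + intermediate ⇌ target (K = 18.0 /M, k = 0.430 /M/min)
    second nucleophile + intermediate → other capture product (k = 8.50 /M/min)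
    target → over-reaction product (k = 0.00100 /min)
    gas ⇌ second nucleophile, rate k5*(csat - [second nucleophile]) (kL = 0.540 /min)

Target over starting material in this flask at 30 h is 1.44 %, under the hold share of 1.61 %. Now carry the hold share to the neighbouring flask with first nucleophile at 1.1 M, the other charges held. Scaled by first nucleophile, it becomes 4.22 %, and on the 16.5 % of starting material left there at 30 h it gives 0.696 % of target. That neighbouring flask stands at 30 h at 0.626 % of target and 79.9 % of other capture product, a ratio of 128.

The readings were generated by integration with made-up constants, noise included.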